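**Retrosynthetic overview**

1. C-9 is set last: the 20-methyl group comes from conjugate methylation of a 9(10)-en-1-one, and the enolate is trapped as a triflate and reduced to the C1=C10 alkene. The ester methyl and the acetate are late adjustments.
2. That enone comes from a tricyclic lactone by hydrogenation of C6=C7 and reductive cleavage of a temporary C19–O–C2 γ-lactone.
3. Key disconnection: C5–C10 and C8–C9 by an intramolecular Diels–Alder reaction of a (5E,7Z)-dienyl ynone. Ring A (tether ring) and ring B (cycloadduct ring) form in the same event.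
4. Enabling feature: the carboxyl carbon C-19 on quaternary C-4 stands 1,3 to C-2 in ring A. A lactone from C-19 to a temporary oxygen on C-2 turns C4–C3–C2 into a rigid cis tether, and C-1 between C-2 and C-10 can be the ketone that activates the C9≡C10 alkyne.
5. Precursors: (5R)-5-(hydroxymethyl)butyrolactone (stereocentre at C-2 bought, C-4 relayed from it by trans-selective enolate methylation) and an alkyne fragment carrying C-9 to C-16 (13E set by a Johnson–Claisen rearrangement).

Key step: step 15

Remark: bi- and tricyclic intermediates are numbered as halimanes (C-1 to C-20; the carboxyl carbon on C-4 is called C-19 and its methyl C-18), and the target is taken as the (4S,5R,8R,9S,13E) isomer that the SMILES defines.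

**Route**

Step 1
Reactants: 1 2-[(tert-butyldimethylsilyl)oxy]acetaldehyde; 2 isopropenylmagnesium bromide
Product: 3 rac-1-[(tert-butyldimethylsilyl)oxy]-3-methylbut-3-en-2-ol
Conditions: THF, −78 to 0 °C
Reagents that add atoms: none
Why: Grignard 1,2-addition to the aldehyde; the carbinol centre is racemic and is destroyed in step 2.

Step 2
Reactants: 3
Product: 5 ethyl (4E)-6-[(tert-butyldimethylsilyl)oxy]-4-methylhex-4-enoate, via ketene acetal 4 (not isolated)
Conditions: MeC(OEt)3, EtCO2H (cat.), 140 °C, EtOH distilled off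
Reagents that add atoms: triethyl orthoacetate, CC(OCC)(OCC)OCC
Why: Johnson–Claisen rearrangement through a chair transition state with the CH2OSi group equatorial, which should give the E trisubstituted alkene (later C13=C14).

Step 3
Reactants: 5
Product: 6 (4E)-6-[(tert-butyldimethylsilyl)oxy]-4-methylhex-4-enal
Conditions: i-Bu2AlH (1.05 equiv), CH2Cl2, −78 °C
Reagents that add atoms: none
Why: partial reduction of the ester to the aldehyde at low temperature through the stable aluminium hemiacetal.

Step 4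
Reactants: 6
Product: 7 tert-butyl(dimethyl){[(2E)-3-methylhept-2-en-6-yn-1-yl]oxy}silane
Conditions: dimethyl (1-diazo-2-oxopropyl)phosphonate, K2CO3, MeOH, 0 to 23 °C
Reagents that add atoms: dimethyl (1-diazo-2-oxopropyl)phosphonate, COP(=O)(OC)C(=[N+]=[N-])C(C)=O
Why: Seyferth–Gilbert homologation in its Ohira–Bestmann form converts the aldehyde into the terminal alkyne (C-9 and C-10) under conditions that leave the silyl ether and the alkene untouched.

Step 5
Reactants: 8 (5R)-5-(hydroxymethyl)dihydrofuran-2(3H)-one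
Product: 9 (5R)-5-({[tert-butyl(diphenyl)silyl]oxy}methyl)dihydrofuran-2(3H)-one
Conditions: TBDPSCl, imidazole, DMF, 23 °C
Reagents that add atoms: tert-butyl(chloro)diphenylsilane, CC(C)(C)[Si](Cl)(c1ccccc1)c1ccccc1
Why: silylation of the primary alcohol gives the bulky C-5 substituent that directs the enolate alkylation in step 7.

Step 6
Reactants: 9
Product: 11 (5R)-5-({[tert-butyl(diphenyl)silyl]oxy}methyl)-3-(hydroxymethyl)dihydrofuran-2(3H)-one (C-3 epimers), via lithium enolate 10 (not isolated)
Conditions: LiN(iPr)2, THF, −78 °C; CH2O (gas), −78 to −40 °C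
Reagents that add atoms: formaldehyde, C=O
Why: aldol addition of the lactone enolate to monomeric formaldehyde introduces the future C-5; the C-3 configuration is irrelevant because this carbon is enolized again in step 7.

Step 7
Reactants: 11
Product: 13 (3S,5R)-5-({[tert-butyl(diphenyl)silyl]oxy}methyl)-3-(hydroxymethyl)-3-methyldihydrofuran-2(3H)-one, via dilithium alkoxide enolate 12 (not isolated)
Conditions: LiN(iPr)2 (2.2 equiv), THF, −78 to −40 °C; MeI, DMPU, −78 to −30 °C
Reagents that add atoms: iodomethane, CI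
Why: Fráter–Seebach-type alkylation of the alkoxide enolate, in which MeI should enter anti to the C-5 CH2OSi group (the established 3,5-trans rule for γ-substituted butyrolactone enolates); this sets quaternary C-4 of the target with the future diene carbon cis to the future C-1.

Step 8
Reactants: 13
Product: 14 (3S,5R)-5-({[tert-butyl(diphenyl)silyl]oxy}methyl)-3-methyl-2-oxooxolane-3-carbaldehyde
Conditions: DMP, CH2Cl2, 0 to 23 °C
Reagents that add atoms: none
Why: Dess–Martin oxidation of the neopentyl primary alcohol under neutral conditions, which avoids retro-aldol cleavage of the non-enolizable formyl lactone.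

Step 9
Reactants: 14
Product: 15 (3S,5R)-5-({[tert-butyl(diphenyl)silyl]oxy}methyl)-3-[(E)-2-iodoethenyl]-3-methyldihydrofuran-2(3H)-one
Conditions: CrCl2, CHI3, THF/1,4-dioxane (1:6), 0 to 23 °C
Reagents that add atoms: iodoform, IC(I)I
Why: Takai olefination, which is E-selective for hindered aldehydes and tolerates the lactone; it sets the 5E alkene.

Step 10
Reactants: 15
Product: 16 (3S,5R)-5-({[tert-butyl(diphenyl)silyl]oxy}methyl)-3-methyl-3-[(1E,3Z)-penta-1,3-dien-1-yl]dihydrofuran-2(3H)-one
Conditions: (Z)-prop-1-en-1-ylboronic acid, Pd(PPh3)4 (5 mol %), K3PO4, THF/H2O, 40 °C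
Reagents that add atoms: (Z)-prop-1-en-1-ylboronic acid, C/C=C\B(O)O
Why: Suzuki–Miyaura coupling proceeds with retention at both alkenyl partners and should deliver the (5E,7Z)-diene that the key step needs.

Step 11
Reactants: 16
Product: 17 (3S,5R)-5-(hydroxymethyl)-3-methyl-3-[(1E,3Z)-penta-1,3-dien-1-yl]dihydrofuran-2(3H)-one
Conditions: Bu4NF, AcOH, THF, 0 to 23 °C
Reagents that add atoms: none
Why: buffered fluoride desilylation frees the future C-1 alcohol without opening the hindered lactone.

Step 12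
Reactants: 17
Product: 18 (2R,4S)-4-methyl-5-oxo-4-[(1E,3Z)-penta-1,3-dien-1-yl]oxolane-2-carbaldehyde
Conditions: DMP, CH2Cl2, 0 to 23 °C
Reagents that add atoms: none
Why: Dess–Martin oxidation gives the α-acyloxy aldehyde under non-basic conditions that should not epimerize C-2.

Step 13
Reactants: 18; 7
Product: 20 (3S,5R)-5-[(6E)-8-{[tert-butyl(dimethyl)silyl]oxy}-1-hydroxy-6-methyloct-6-en-2-yn-1-yl]-3-methyl-3-[(1E,3Z)-penta-1,3-dien-1-yl]dihydrofuran-2(3H)-one (carbinol epimers), via lithium acetylide 19 (not isolated)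
Conditions: 7, n-BuLi, THF, −78 °C; then 18, −78 °C
Reagents that add atoms: none
Why: acetylide 1,2-addition to the aldehyde, which at −78 °C is far more reactive than the lactone; the new carbinol centre is oxidized away in step 14.

Step 14
Reactants: 20
Product: 21 (3S,5R)-5-[(6E)-8-{[tert-butyl(dimethyl)silyl]oxy}-6-methyloct-6-en-2-ynoyl]-3-methyl-3-[(1E,3Z)-penta-1,3-dien-1-yl]dihydrofuran-2(3H)-one
Conditions: DMP, CH2Cl2, 0 to 23 °C
Reagents that add atoms: none
Why: Dess–Martin oxidation of the propargylic alcohol gives the ynone dienophile without base, so C-2 and the Z alkene should stay intact.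

Step 15
Reactants: 21
Product: 22 (2R,4S,5R,8R,13E)-15-[(tert-butyldimethylsilyl)oxy]-1-oxo-20-norhalima-6,9,13-trien-19,2-olide
Conditions: PhMe (0.01 M), BHT (cat.), 110 °C
Reagents that add atoms: none
Why: Thermal intramolecular Diels–Alder reaction (concerted, asynchronous [4+2]) between the (5E,7Z)-diene and the ketone-activated C9≡C10 alkyne, the closest known cases being cycloadditions of deca-7,9-dien-1-yn-3-ones and of dienes with a Z terminus. Ring A closes as the tether ring through the C5–C10 bond (six-membered chair inside a 6-oxabicyclo[3.2.1]octanone) and ring B closes as the cycloadduct ring through the C8–C9 bond (cyclohexa-1,4-diene). C-5 is set by the lactone bridge: C-19 and the oxygen on C-2 must stand 1,3-diaxial on ring A and C-6 must lie equatorial to reach C-9, so H-5 ends anti to C-19. C-8 is set by suprafacial addition to the diene, whose 7Z geometry places the inside methyl C-17 cis to the inside H-5. The step needs diene face selectivity and retention of the Z geometry; the first is enforced by the bridged transition state (from the other face ring B cannot close) and the second by the moderate temperature that the ynone allows, while an alkyne has no endo/exo issue and the tether fixes the regiochemistry. The adduct carries the C9=C10 enone that later sets C-9 and becomes the C1=C10 alkene.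

Step 16
Reactants: 22
Product: 23 (2R,4S,5R,8R,13E)-15-[(tert-butyldimethylsilyl)oxy]-1-oxo-20-norhalima-9,13-dien-19,2-olide
Conditions: H2 (1 atm), RhCl(PPh3)3 (10 mol %), PhH/EtOH, 23 °C
Reagents that add atoms: none
Why: homogeneous hydrogenation should reduce the unhindered cis-disubstituted C6=C7 bond much faster than the tetrasubstituted enone or the trisubstituted side-chain alkene, and it removes the risk of aromatizing the cyclohexa-1,4-diene.

Step 17
Reactants: 23
Product: 24 (4S,5R,8R,13E)-15-[(tert-butyldimethylsilyl)oxy]-1-oxo-20-norhalima-9,13-dien-19-oic acid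
Conditions: SmI2 (2.5 equiv), THF/MeOH, −78 °C
Reagents that add atoms: none
Why: reductive cleavage of an α-acyloxy ketone by SmI2 (ketyl formation, loss of carboxylate, protonation of the enolate at C-2) unties the temporary lactone, so C-2 becomes CH2, C-19 the free acid, and the bought stereocentre disappears.

Step 18
Reactants: 24
Product: 25 methyl (4S,5R,8R,13E)-15-[(tert-butyldimethylsilyl)oxy]-1-oxo-20-norhalima-9,13-dien-19-oate
Conditions: Me3SiCHN2, PhMe/MeOH, 0 °C
Reagents that add atoms: (trimethylsilyl)diazomethane, C[Si](C)(C)C=[N+]=[N-]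
Why: esterification of the hindered tertiary acid by O-alkylation with diazomethane generated in the flask, which needs no attack at the neopentyl carbonyl.

Step 19
Reactants: 25
Product: 27 methyl (4S,5R,8R,9S,13E)-15-[(tert-butyldimethylsilyl)oxy]-1-{[(trifluoromethyl)sulfonyl]oxy}halima-1(10),13-dien-19-oate, via lithium enolate 26 (not isolated)
Conditions: MeLi, CuI, Et2O, 0 °C (gives Me2CuLi); 25, −20 to 0 °C; then N-(5-chloropyridin-2-yl)-1,1,1-trifluoro-N-[(trifluoromethyl)sulfonyl]methanesulfonamide, THF, −78 to 23 °C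
Reagents that add atoms: methyllithium (used as Me2CuLi), C[Li]; N-(5-chloropyridin-2-yl)-1,1,1-trifluoro-N-[(trifluoromethyl)sulfonyl]methanesulfonamide, FC(F)(F)S(=O)(=O)N(c1ccc(Cl)cn1)S(=O)(=O)C(F)(F)F
Why: conjugate addition of the Gilman cuprate, in which the methyl group should enter C-9 axially on the ring B half-chair from the face of H-5 (the other face would need a twist-boat), placing C-20 cis to C-17 and the side chain equatorial; the regiodefined C1–C10 enolate is then trapped as the enol triflate.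

Step 20
Reactants: 27
Product: 28 methyl (4S,5R,8R,9S,13E)-15-[(tert-butyldimethylsilyl)oxy]halima-1(10),13-dien-19-oate
Conditions: Pd(OAc)2 (5 mol %), PPh3, HCO2H, n-Bu3N, DMF, 60 °C
Reagents that add atoms: none
Why: palladium-catalysed formate reduction of the enol triflate replaces the triflate by hydrogen, so the alkene stays where the enolate was, at C1=C10.

Step 21
Reactants: 28
Product: 29 methyl (4S,5R,8R,9S,13E)-15-hydroxyhalima-1(10),13-dien-19-oate
Conditions: Bu4NF, THF, 0 °C
Reagents that add atoms: none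
Why: fluoride cleavage of the primary allylic silyl ether, to which the hindered methyl ester and both alkenes are inert.

Step 22
Reactants: 29
Product: 30 methyl (4S,5R,8R,9S,13E)-15-acetoxyhalima-1(10),13-dien-19-oate (CNP0209995.1)
Conditions: Ac2O, pyridine, DMAP (cat.), CH2Cl2, 23 °C
Reagents that add atoms: acetic anhydride, CC(=O)OC(C)=O
Why: standard acylation of the primary allylic alcohol gives the target.

**Compound list**

1 | 2-[(tert-butyldimethylsilyl)oxy]acetaldehyde | O=CCO[Si](C)(C)C(C)(C)C | starting material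
2 | isopropenylmagnesium bromide | CC(=C)[Mg]Br | starting material
3 | rac-1-[(tert-butyldimethylsilyl)oxy]-3-methylbut-3-en-2-ol | CC(=C)C(O)CO[Si](C)(C)C(C)(C)C | intermediate
4 | ketene acetal of 3 (1-ethoxyvinyl ether) | C=C(OCC)OC(CO[Si](C)(C)C(C)(C)C)C(C)=C | intermediate
5 | ethyl (4E)-6-[(tert-butyldimethylsilyl)oxy]-4-methylhex-4-enoate | CCOC(=O)CC/C(C)=C/CO[Si](C)(C)C(C)(C)C | intermediate
6 | (4E)-6-[(tert-butyldimethylsilyl)oxy]-4-methylhex-4-enal | O=CCC/C(C)=C/CO[Si](C)(C)C(C)(C)C | intermediate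
7 | tert-butyl(dimethyl){[(2E)-3-methylhept-2-en-6-yn-1-yl]oxy}silane | C#CCC/C(C)=C/CO[Si](C)(C)C(C)(C)C | intermediate
8 | (5R)-5-(hydroxymethyl)dihydrofuran-2(3H)-one | O=C1O[C@@H](CO)CC1 | starting material
9 | (5R)-5-({[tert-butyl(diphenyl)silyl]oxy}methyl)dihydrofuran-2(3H)-one | O=C1O[C@@H](CO[Si](c2ccccc2)(c2ccccc2)C(C)(C)C)CC1 | intermediate
10 | lithium enolate of 9 | [Li]OC1=CC[C@H](CO[Si](c2ccccc2)(c2ccccc2)C(C)(C)C)O1 | intermediate
11 | (5R)-5-({[tert-butyl(diphenyl)silyl]oxy}methyl)-3-(hydroxymethyl)dihydrofuran-2(3H)-one (C-3 epimers) | O=C1O[C@@H](CO[Si](c2ccccc2)(c2ccccc2)C(C)(C)C)CC1CO | intermediate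
12 | dilithium alkoxide enolate of 11 | [Li]OCC1=C(O[Li])O[C@@H](CO[Si](c2ccccc2)(c2ccccc2)C(C)(C)C)C1 | intermediate
13 | (3S,5R)-5-({[tert-butyl(diphenyl)silyl]oxy}methyl)-3-(hydroxymethyl)-3-methyldihydrofuran-2(3H)-one | O=C1O[C@@H](CO[Si](c2ccccc2)(c2ccccc2)C(C)(C)C)C[C@@]1(C)CO | intermediate
14 | (3S,5R)-5-({[tert-butyl(diphenyl)silyl]oxy}methyl)-3-methyl-2-oxooxolane-3-carbaldehyde | O=C1O[C@@H](CO[Si](c2ccccc2)(c2ccccc2)C(C)(C)C)C[C@@]1(C)C=O | intermediate
15 | (3S,5R)-5-({[tert-butyl(diphenyl)silyl]oxy}methyl)-3-[(E)-2-iodoethenyl]-3-methyldihydrofuran-2(3H)-one | O=C1O[C@@H](CO[Si](c2ccccc2)(c2ccccc2)C(C)(C)C)C[C@@]1(C)/C=C/I | intermediate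
16 | (3S,5R)-5-({[tert-butyl(diphenyl)silyl]oxy}methyl)-3-methyl-3-[(1E,3Z)-penta-1,3-dien-1-yl]dihydrofuran-2(3H)-one | O=C1O[C@@H](CO[Si](c2ccccc2)(c2ccccc2)C(C)(C)C)C[C@@]1(C)/C=C/C=C\C | intermediate
17 | (3S,5R)-5-(hydroxymethyl)-3-methyl-3-[(1E,3Z)-penta-1,3-dien-1-yl]dihydrofuran-2(3H)-one | O=C1O[C@@H](CO)C[C@@]1(C)/C=C/C=C\C | intermediate
18 | (2R,4S)-4-methyl-5-oxo-4-[(1E,3Z)-penta-1,3-dien-1-yl]oxolane-2-carbaldehyde | O=C1O[C@@H](C=O)C[C@@]1(C)/C=C/C=C\C | intermediate
19 | lithium acetylide of 7 | [Li]C#CCC/C(C)=C/CO[Si](C)(C)C(C)(C)C | intermediate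
20 | (3S,5R)-5-[(6E)-8-{[tert-butyl(dimethyl)silyl]oxy}-1-hydroxy-6-methyloct-6-en-2-yn-1-yl]-3-methyl-3-[(1E,3Z)-penta-1,3-dien-1-yl]dihydrofuran-2(3H)-one (carbinol epimers) | O=C1O[C@@H](C(O)C#CCC/C(C)=C/CO[Si](C)(C)C(C)(C)C)C[C@@]1(C)/C=C/C=C\C | intermediate
21 | (3S,5R)-5-[(6E)-8-{[tert-butyl(dimethyl)silyl]oxy}-6-methyloct-6-en-2-ynoyl]-3-methyl-3-[(1E,3Z)-penta-1,3-dien-1-yl]dihydrofuran-2(3H)-one | O=C1O[C@@H](C(=O)C#CCC/C(C)=C/CO[Si](C)(C)C(C)(C)C)C[C@@]1(C)/C=C/C=C\C | intermediate
22 | (2R,4S,5R,8R,13E)-15-[(tert-butyldimethylsilyl)oxy]-1-oxo-20-norhalima-6,9,13-trien-19,2-olide | O=C1O[C@@H]2C[C@@]1(C)[C@@H]1C=C[C@@H](C)C(CC/C(C)=C/CO[Si](C)(C)C(C)(C)C)=C1C2=O | intermediate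
23 | (2R,4S,5R,8R,13E)-15-[(tert-butyldimethylsilyl)oxy]-1-oxo-20-norhalima-9,13-dien-19,2-olide | O=C1O[C@@H]2C[C@@]1(C)[C@@H]1CC[C@@H](C)C(CC/C(C)=C/CO[Si](C)(C)C(C)(C)C)=C1C2=O | intermediate
24 | (4S,5R,8R,13E)-15-[(tert-butyldimethylsilyl)oxy]-1-oxo-20-norhalima-9,13-dien-19-oic acid | OC(=O)[C@@]1(C)CCC(=O)C2=C(CC/C(C)=C/CO[Si](C)(C)C(C)(C)C)[C@H](C)CC[C@@H]12 | intermediate
25 | methyl (4S,5R,8R,13E)-15-[(tert-butyldimethylsilyl)oxy]-1-oxo-20-norhalima-9,13-dien-19-oate | COC(=O)[C@@]1(C)CCC(=O)C2=C(CC/C(C)=C/CO[Si](C)(C)C(C)(C)C)[C@H](C)CC[C@@H]12 | intermediate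
26 | lithium enolate: methyl (4S,5R,8R,9S,13E)-15-[(tert-butyldimethylsilyl)oxy]-1-(lithiooxy)halima-1(10),13-dien-19-oate | COC(=O)[C@@]1(C)CCC(O[Li])=C2[C@H]1CC[C@@H](C)[C@]2(C)CC/C(C)=C/CO[Si](C)(C)C(C)(C)C | intermediate
27 | methyl (4S,5R,8R,9S,13E)-15-[(tert-butyldimethylsilyl)oxy]-1-{[(trifluoromethyl)sulfonyl]oxy}halima-1(10),13-dien-19-oate | COC(=O)[C@@]1(C)CCC(OS(=O)(=O)C(F)(F)F)=C2[C@H]1CC[C@@H](C)[C@]2(C)CC/C(C)=C/CO[Si](C)(C)C(C)(C)C | intermediate
28 | methyl (4S,5R,8R,9S,13E)-15-[(tert-butyldimethylsilyl)oxy]halima-1(10),13-dien-19-oate | COC(=O)[C@@]1(C)CCC=C2[C@H]1CC[C@@H](C)[C@]2(C)CC/C(C)=C/CO[Si](C)(C)C(C)(C)C | intermediate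
29 | methyl (4S,5R,8R,9S,13E)-15-hydroxyhalima-1(10),13-dien-19-oate | COC(=O)[C@@]1(C)CCC=C2[C@H]1CC[C@@H](C)[C@]2(C)CC/C(C)=C/CO | intermediate
30 | methyl (4S,5R,8R,9S,13E)-15-acetoxyhalima-1(10),13-dien-19-oate (CNP0209995.1) | COC(=O)[C@@]1(C)CCC=C2[C@H]1CC[C@@H](C)[C@]2(C)CC/C(C)=C/COC(C)=O | target

**Step count and risks**

Total step count: 22. Longest linear sequence: 18 steps (steps 5 to 22, from lactone 8); the alkyne branch (steps 1 to 4) joins at step 13.

Steps most likely to fail:

Step 15. The inside methyl of the Z terminus slows the cycloaddition. At the temperature then needed, the 7Z alkene may isomerize to 7E (which would give the C-8 epimer) or undergo a 1,5-hydrogen shift, and the acidic C-2 of the α-acyloxy ynone may epimerize to the trans lactone, which cannot cyclize. Fallback: set out from carbinol 20 and close both rings before the ketone is made. A cycloisomerization of the unactivated dienyne catalysed by zerovalent nickel (Ni(cod)2, tris(2-biphenylyl) phosphite, THF, 25 °C) runs through a metallacycle at room temperature. It should keep the diene geometry, and the same lactone bridge should control C-5. It should give the tricyclic dienol F1, whose Dess–Martin oxidation comes back to the route at 22.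

Step 19. The tetrasubstituted, doubly β-branched enone may resist conjugate addition (enolization or 1,2-addition instead), and axial delivery on the H-5 face may not dominate. Fallback: set out from 25 and form the C9–C20 bond by a directed allylic substitution. Reduction with KBH(s-Bu)3 (THF, −78 °C) should give the axial allylic alcohol F2 with the hydroxyl on the H-5 face. Esterification with 2-(diphenylphosphanyl)benzoic acid (DCC, DMAP) should give the phosphanylbenzoate F3. MeMgBr with CuBr·SMe2 (Et2O, 23 °C) should then deliver methyl to C-9 syn to the leaving group, with transposition of the alkene to C1=C10. This skips the triflate and comes back to the route at 28.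

Step 7. The dianion may lose formaldehyde by retro-aldol cleavage on warming, and the aggregated alkoxide may erode the anti selectivity of the methylation. Fallback: set out from 9 and build the quaternary centre without a β-oxygen. Alkylation with allyl bromide (LiN(iPr)2, THF, −78 °C) should give the allyl lactone F4. A second enolization and MeI, again anti to the C-5 substituent, should give the allyl methyl lactone F5. Isomerization of the allyl group with RuHCl(CO)(PPh3)3 (PhMe, 80 °C) should give the (E)-propenyl lactone F6, and ozonolysis (O3, CH2Cl2, −78 °C; Me2S) comes back to the route at 14.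

**Further compounds**

F1 | step 15 | (2R,4S,5R,8R,13E)-15-[(tert-butyldimethylsilyl)oxy]-1-hydroxy-20-norhalima-6,9,13-trien-19,2-olide (C-1 epimers) | O=C1O[C@@H]2C[C@@]1(C)[C@@H]1C=C[C@@H](C)C(CC/C(C)=C/CO[Si](C)(C)C(C)(C)C)=C1C2O
F2 | step 19 | methyl (4S,5R,8R,13E)-15-[(tert-butyldimethylsilyl)oxy]-1-hydroxy-20-norhalima-9,13-dien-19-oate (1-OH cis to H-5) | COC(=O)[C@@]1(C)CC[C@H](O)C2=C(CC/C(C)=C/CO[Si](C)(C)C(C)(C)C)[C@H](C)CC[C@@H]12
F3 | step 19 | 2-(diphenylphosphanyl)benzoate of F2 | COC(=O)[C@@]1(C)CC[C@H](OC(=O)c3ccccc3P(c3ccccc3)c3ccccc3)C2=C(CC/C(C)=C/CO[Si](C)(C)C(C)(C)C)[C@H](C)CC[C@@H]12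
F4 | step 7 | (5R)-5-({[tert-butyl(diphenyl)silyl]oxy}methyl)-3-(prop-2-en-1-yl)dihydrofuran-2(3H)-one (C-3 epimers) | O=C1O[C@@H](CO[Si](c2ccccc2)(c2ccccc2)C(C)(C)C)CC1CC=C
F5 | step 7 | (3R,5R)-5-({[tert-butyl(diphenyl)silyl]oxy}methyl)-3-methyl-3-(prop-2-en-1-yl)dihydrofuran-2(3H)-one | O=C1O[C@@H](CO[Si](c2ccccc2)(c2ccccc2)C(C)(C)C)C[C@@]1(C)CC=C
F6 | step 7 | (3S,5R)-5-({[tert-butyl(diphenyl)silyl]oxy}methyl)-3-methyl-3-[(E)-prop-1-en-1-yl]dihydrofuran-2(3H)-one | O=C1O[C@@H](CO[Si](c2ccccc2)(c2ccccc2)C(C)(C)C)C[C@@]1(C)/C=C/C
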